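**Strategy.** Ring A is made last on the hydrophenanthrene half (abietane numbering). In the enantiopure 3-isopropylidene-2-tetralone 17 (rings B and C), C1 and C4 lie 1,4 to each other across the quaternary carbon C10 and the ring-fusion carbon C5, and the C6 ketone makes C4 an electrophilic enone terminus. A photoredox radical (4+2) annulation clips vinylboronic pinacol ester between them: a C1 radical from a decarboxylated C10 acetic ester adds to the alkene, and the α-boryl radical closes on C4. One operation forms C1–C2 and C3–C4, the gem-dimethyl carbon and a C3 boronate, the masked 3β-hydroxyl. The C6 ketone then guides the union with the naphthalene half.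

Key step: step 12

**Remarks on the chemistry**
- Numbering: abietane locants (C1–C14, C20) are used for the hydrophenanthrene half in all intermediates (ring A = C1–C5, C10; ring B = C5–C10; ring C = C8, C9, C11–C14). Primed locants are used for the naphthalene half (oxygen on C2', link on C3'). β is the face of the C10 methyl group.
- Assumption: (R)-t-BuPyOx is taken to deliver (S)-5, by analogy with the facial sense of this catalyst on β-methyl cyclic enones. If the sense is opposite, the (S) ligand is used.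
- Compound 14 is drawn as the open hydroxy ketone; equilibration with its cyclic hemiketal is of no consequence.

**Route**

Step 1
Reactants: 1 4-bromo-1-iodo-2-methoxybenzene
Product: 2 4-bromo-2-methoxy-1-(propan-2-yl)benzene
Conditions: i-PrZnBr (1.1 equiv), Pd(OAc)2 (1 mol%), CPhos (2 mol%), THF/toluene, 0 °C → rt
Reagents that add atoms: isopropylzinc bromide, CC(C)[Zn]Br
Why: Negishi coupling in which oxidative addition at C–I is much faster than at C–Br, while CPhos suppresses isomerisation of the secondary alkyl group.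

Step 2
Reactants: 2 4-bromo-2-methoxy-1-(propan-2-yl)benzene
Product: 3 [3-methoxy-4-(propan-2-yl)phenyl]boronic acid
Conditions: B2(OH)4, Pd(OAc)2 (2 mol%), XPhos (4 mol%), KOAc, EtOH, 80 °C; aqueous work-up
Reagents that add atoms: tetrahydroxydiboron, OB(O)B(O)O
Why: Miyaura-type borylation of an unhindered aryl bromide with tetrahydroxydiboron should give the boronic acid directly.

Step 3
Reactants: 3 [3-methoxy-4-(propan-2-yl)phenyl]boronic acid, 4 3-methylcyclopent-2-en-1-one
Product: 5 (S)-3-[3-methoxy-4-(propan-2-yl)phenyl]-3-methylcyclopentan-1-one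
Conditions: Pd(OCOCF3)2 (5 mol%), (R)-t-BuPyOx (6 mol%), NH4PF6 (30 mol%), H2O (5 equiv), ClCH2CH2Cl, 40 °C
Reagents that add atoms: none
Why: Divalent-palladium-catalysed asymmetric conjugate addition of an arylboronic acid to a β-methyl cyclic enone; the pyridine-oxazoline ligand selects the enone face and so sets the benzylic quaternary centre (later C10).

Step 4
Reactants: 5 (S)-3-[3-methoxy-4-(propan-2-yl)phenyl]-3-methylcyclopentan-1-one
Product: 6 {[(S)-4-[3-methoxy-4-(propan-2-yl)phenyl]-4-methylcyclopent-1-en-1-yl]oxy}trimethylsilane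
Conditions: LiN(i-Pr)2, Me3SiCl, THF, −78 °C
Reagents that add atoms: chlorotrimethylsilane, C[Si](C)(C)Cl
Why: Kinetic deprotonation should occur at the α-CH2 remote from the quaternary carbon, and O-silylation fixes this regiochemistry in the silyl enol ether.

Step 5
Reactants: 6 {[(S)-4-[3-methoxy-4-(propan-2-yl)phenyl]-4-methylcyclopent-1-en-1-yl]oxy}trimethylsilane
Product: 9 (S)-4-[3-methoxy-4-(propan-2-yl)phenyl]-4-methyloxan-2-one, via aldehyde acid 7 (not isolated), via hydroxy acid 8 (not isolated)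
Conditions: O3, CH2Cl2/MeOH, −78 °C; NaBH4, −78 °C → rt; then 2 M HCl, rt
Reagents that add atoms: ozone, [O-][O+]=O
Why: Ozonolysis of the silyl enol ether cleaves the ring into an acid arm (CH2 next to the quaternary carbon) and an aldehyde arm; borohydride reduction and acid lactonisation give the δ-lactone, leaving the stereocentre untouched.

Step 6
Reactants: 9 (S)-4-[3-methoxy-4-(propan-2-yl)phenyl]-4-methyloxan-2-one
Product: 10 (S)-4-[2-bromo-5-methoxy-4-(propan-2-yl)phenyl]-4-methyloxan-2-one
Conditions: NBS, MeCN, 0 °C → rt, dark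
Reagents that add atoms: N-bromosuccinimide, O=C1CCC(=O)N1Br
Why: Electrophilic aromatic bromination should go para to the methoxy group (the later C8), because the other ortho position is blocked by isopropyl and the remaining one is flanked on both sides.

Step 7
Reactants: 10 (S)-4-[2-bromo-5-methoxy-4-(propan-2-yl)phenyl]-4-methyloxan-2-one
Product: 13 (S)-4-[2-bromo-5-methoxy-4-(propan-2-yl)phenyl]-4-methyl-3-(propan-2-ylidene)oxan-2-one, via aldol adduct 11 (not isolated), via tertiary acetate 12 (not isolated)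
Conditions: LiN(i-Pr)2, THF, −78 °C; acetone; Ac2O, −78 → 0 °C; then DBU, rt → 50 °C
Reagents that add atoms: acetone, CC(C)=O
Why: Aldol addition of the lactone enolate (its only enolisable position is the later C5) to acetone, acetylation of the alkoxide and E1cB elimination should give the conjugated isopropylidene lactone.

Step 8
Reactants: 13 (S)-4-[2-bromo-5-methoxy-4-(propan-2-yl)phenyl]-4-methyl-3-(propan-2-ylidene)oxan-2-one
Product: 14 (S)-4-[2-bromo-5-methoxy-4-(propan-2-yl)phenyl]-6-hydroxy-4-methyl-3-(propan-2-ylidene)hexan-2-one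
Conditions: MeLi (1.1 equiv), THF, −78 °C; aq. NH4Cl
Reagents that add atoms: methyllithium, [Li]C
Why: 1,2-Addition of methyllithium to the lactone gives a lithium hemiketal that is stable at −78 °C, so a single methyl (the later C7) is delivered and the ring opens to the methyl ketone on work-up.

Step 9
Reactants: 14 (S)-4-[2-bromo-5-methoxy-4-(propan-2-yl)phenyl]-6-hydroxy-4-methyl-3-(propan-2-ylidene)hexan-2-one
Product: 15 (S)-3-[2-bromo-5-methoxy-4-(propan-2-yl)phenyl]-3-methyl-5-oxo-4-(propan-2-ylidene)hexanoic acid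
Conditions: TEMPO (20 mol%), PhI(OAc)2 (2.5 equiv), MeCN/H2O 1:1, rt
Reagents that add atoms: water, O
Why: Oxoammonium-mediated oxidation of the primary alcohol through the aldehyde hydrate gives the carboxylic acid without touching the tetrasubstituted enone or the arene.

Step 10
Reactants: 15 (S)-3-[2-bromo-5-methoxy-4-(propan-2-yl)phenyl]-3-methyl-5-oxo-4-(propan-2-ylidene)hexanoic acid
Product: 16 2-[(1R)-7-methoxy-1-methyl-3-oxo-6-(propan-2-yl)-2-(propan-2-ylidene)-1,2,3,4-tetrahydronaphthalen-1-yl]acetic acid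
Conditions: Pd2(dba)3 (5 mol%), Xantphos (12 mol%), Cs2CO3 (3.5 equiv), 1,4-dioxane, 100 °C; acidic work-up
Reagents that add atoms: none
Why: Palladium-catalysed intramolecular α-arylation of the methyl ketone (Buchwald–Hartwig enolate arylation) closes the six-membered ring B by forming C7–C8; the acid is carried as its cesium salt and the CIP letter changes only because the priorities change.

Step 11
Reactants: 16 2-[(1R)-7-methoxy-1-methyl-3-oxo-6-(propan-2-yl)-2-(propan-2-ylidene)-1,2,3,4-tetrahydronaphthalen-1-yl]acetic acid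
Product: 17 1,3-dioxoisoindolin-2-yl 2-[(1R)-7-methoxy-1-methyl-3-oxo-6-(propan-2-yl)-2-(propan-2-ylidene)-1,2,3,4-tetrahydronaphthalen-1-yl]acetate
Conditions: N-hydroxyphthalimide, N,N'-diisopropylcarbodiimide, DMAP (cat.), CH2Cl2, rt
Reagents that add atoms: N-hydroxyphthalimide, O=C1c2ccccc2C(=O)N1O
Why: Carbodiimide esterification gives the redox-active ester, which is the precursor of the C1 radical.

Step 12
Reactants: 17 1,3-dioxoisoindolin-2-yl 2-[(1R)-7-methoxy-1-methyl-3-oxo-6-(propan-2-yl)-2-(propan-2-ylidene)-1,2,3,4-tetrahydronaphthalen-1-yl]acetate, 18 4,4,5,5-tetramethyl-2-vinyl-1,3,2-dioxaborolane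
Product: 19 12-methoxy-3β-(4,4,5,5-tetramethyl-1,3,2-dioxaborolan-2-yl)abieta-8,11,13-trien-6-one (5α-H, 10β-CH3)
Conditions: 18 (5 equiv), [Ru(bpy)3](PF6)2 (2 mol%), Hantzsch ester (1.5 equiv, added in portions), CH2Cl2 (0.05 M), blue LEDs, rt
Reagents that add atoms: none
Why: Proposed new method: the photoexcited ruthenium complex is quenched by the Hantzsch ester, and the reduced complex transfers one electron to the N-acyloxyphthalimide 17, which loses phthalimide anion and CO2 to leave the primary radical at C1; this radical adds to the CH2 terminus of 18 (C1–C2), the resulting α-boryl radical at C3 attacks C4, the β-carbon of the C6 isopropylidene ketone (C3–C4), and the tertiary α-keto radical at C5 takes a hydrogen atom from the Hantzsch ester. The closest known reaction types are the photoredox decarboxylative Giese addition of redox-active esters to vinyl boronic esters and radical addition–cyclisation (annulation) cascades; their merger into a (4+2) annulation through an α-boryl radical has not been shown on this substrate class. Ring A is closed in the 6-endo-trig mode, favoured over 5-exo because C5 is fully substituted and only attack at C4 gives a carbonyl-stabilised radical. C3 should be set in a chair-like transition state with the bulky boronate equatorial (3β), and C5 should receive its hydrogen on the α face opposite the axial C10 methyl, which is also the thermodynamically preferred trans ring fusion at this epimerisable centre. The step needs intermolecular addition to 18 to outrun hydrogen transfer and the slow neophyl-type aryl shift, and ring closure to outrun reduction of the α-boryl radical; the fivefold excess of 18, the poor intermolecular acceptor quality of the tetrasubstituted enone and portionwise addition of the hydrogen donor are meant to secure this. The existing C10 centre is not touched and relays its configuration to C3 and C5.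

Step 13
Reactants: 20 6-methoxy-3,4-dihydronaphthalen-1(2H)-one
Product: 21 5-bromo-6-methoxy-3,4-dihydronaphthalen-1(2H)-one
Conditions: NBS, H2SO4 (cat.), H2O, 60 °C
Reagents that add atoms: N-bromosuccinimide, O=C1CCC(=O)N1Br
Why: Electrophilic aromatic bromination should occur at C5, which is ortho to the methoxy group and additionally activated by the ring alkyl substituent.

Step 14
Reactants: 21 5-bromo-6-methoxy-3,4-dihydronaphthalen-1(2H)-one
Product: 22 6-methoxy-5-(propan-2-yl)-3,4-dihydronaphthalen-1(2H)-one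
Conditions: i-PrZnBr (1.5 equiv), Pd(OAc)2 (2 mol%), CPhos (4 mol%), THF/toluene, rt → 40 °C
Reagents that add atoms: isopropylzinc bromide, CC(C)[Zn]Br
Why: Negishi coupling of a secondary alkylzinc reagent, which tolerates the ketone, installs the later C1' isopropyl group.

Step 15
Reactants: 22 6-methoxy-5-(propan-2-yl)-3,4-dihydronaphthalen-1(2H)-one
Product: 23 6-methoxy-2-methyl-5-(propan-2-yl)-3,4-dihydronaphthalen-1(2H)-one (racemic)
Conditions: LiN(i-Pr)2 (1.05 equiv), THF, −78 °C; MeI, −78 → 0 °C
Reagents that add atoms: iodomethane, CI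
Why: Enolate alkylation at the only α-position introduces the later C6' methyl group; the new centre is removed on aromatisation.

Step 16
Reactants: 23 6-methoxy-2-methyl-5-(propan-2-yl)-3,4-dihydronaphthalen-1(2H)-one
Product: 24 6-methoxy-2-methyl-5-(propan-2-yl)-3,4-dihydronaphthalen-1-yl trifluoromethanesulfonate
Conditions: KN(SiMe3)2, THF, −78 °C; PhNTf2, −78 °C → rt
Reagents that add atoms: N-phenylbis(trifluoromethanesulfonimide), O=S(=O)(N(c1ccccc1)S(=O)(=O)C(F)(F)F)C(F)(F)F
Why: O-Triflation of the potassium enolate gives the enol triflate and turns the ketone carbon into a cross-coupling site.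

Step 17
Reactants: 24 6-methoxy-2-methyl-5-(propan-2-yl)-3,4-dihydronaphthalen-1-yl trifluoromethanesulfonate
Product: 25 6-methoxy-2-methyl-5-(propan-2-yl)naphthalen-1-yl trifluoromethanesulfonate
Conditions: DDQ, toluene, 80 °C
Reagents that add atoms: none
Why: DDQ dehydrogenation of the electron-rich 1,2-dihydronaphthalene is driven by aromatisation.

Step 18
Reactants: 25 6-methoxy-2-methyl-5-(propan-2-yl)naphthalen-1-yl trifluoromethanesulfonate, 26 4-methylpent-1-en-3-ol
Product: 27 1-[6-methoxy-2-methyl-5-(propan-2-yl)naphthalen-1-yl]-4-methylpentan-3-one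
Conditions: Pd(OAc)2 (5 mol%), P(o-tol)3 (10 mol%), LiCl, Et3N, DMF, 100 °C
Reagents that add atoms: none
Why: Heck arylation of the allylic alcohol at its terminal carbon, followed by β-hydride elimination toward the carbinol and enol–keto tautomerisation, gives the β-aryl ketone side chain directly.

Step 19
Reactants: 27 1-[6-methoxy-2-methyl-5-(propan-2-yl)naphthalen-1-yl]-4-methylpentan-3-one
Product: 28 2-{2-[6-methoxy-2-methyl-5-(propan-2-yl)naphthalen-1-yl]ethyl}-2-(propan-2-yl)-1,3-dioxolane
Conditions: HOCH2CH2OH, p-TsOH (cat.), benzene, reflux (Dean–Stark)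
Reagents that add atoms: ethylene glycol, OCCO
Why: Acid-catalysed ketalisation masks the side-chain ketone against the organolithium of step 20 and the hydride of step 22.

Step 20
Reactants: 28 2-{2-[6-methoxy-2-methyl-5-(propan-2-yl)naphthalen-1-yl]ethyl}-2-(propan-2-yl)-1,3-dioxolane
Product: 30 2-{2-[7-iodo-6-methoxy-2-methyl-5-(propan-2-yl)naphthalen-1-yl]ethyl}-2-(propan-2-yl)-1,3-dioxolane, via aryllithium 29 (not isolated)
Conditions: n-BuLi, TMEDA, Et2O, 0 °C → rt; I2, THF, −78 °C → rt
Reagents that add atoms: iodine, II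
Why: Directed ortho-metalation by the methoxy group can only occur at the free ortho position (C3' of the target, the other being blocked by isopropyl), and iodine traps the aryllithium.

Step 21
Reactants: 19 12-methoxy-3β-(4,4,5,5-tetramethyl-1,3,2-dioxaborolan-2-yl)abieta-8,11,13-trien-6-one, 30 2-{2-[7-iodo-6-methoxy-2-methyl-5-(propan-2-yl)naphthalen-1-yl]ethyl}-2-(propan-2-yl)-1,3-dioxolane
Product: 31 12-methoxy-3β-(4,4,5,5-tetramethyl-1,3,2-dioxaborolan-2-yl)abieta-8,11,13-trien-6-one carrying at C7 (α) the 1'-isopropyl-2'-methoxy-6'-methyl-5'-{2-[2-(propan-2-yl)-1,3-dioxolan-2-yl]ethyl}naphthalen-3'-yl group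
Conditions: Pd2(dba)3 (2.5 mol%), XPhos (6 mol%), K3PO4 (2.5 equiv), toluene, 90 °C
Reagents that add atoms: none
Why: Palladium-catalysed α-arylation of the β-tetralone at its benzylic C7 (C5 is a hindered methine; the secondary alkyl boronate is inert); the epimerisable C7 should settle with the aryl group pseudoaxial (α), which avoids peri strain with H14.

Step 22
Reactants: 31 the 7α-aryl 6-ketone
Product: 32 the corresponding 6β-alcohol: 12-methoxy-7α-(naphthalen-3'-yl as in 31)-3β-(4,4,5,5-tetramethyl-1,3,2-dioxaborolan-2-yl)abieta-8,11,13-trien-6β-ol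
Conditions: NaBH4, MeOH/THF, 0 °C
Reagents that add atoms: none
Why: Borohydride reduction should deliver hydride to the α face of C6, because the β face is shielded by the 1,3-diaxial methyl groups on C10 and C4, giving the axial 6β-alcohol trans-diaxial to the 7α-aryl group.

Step 23
Reactants: 32 the 6β-alcohol
Product: 34 12-hydroxy-7α-[2'-hydroxy-1'-isopropyl-6'-methyl-5'-(4-methyl-3-oxopentyl)naphthalen-3'-yl]-3β-(4,4,5,5-tetramethyl-1,3,2-dioxaborolan-2-yl)abieta-8,11,13-trien-6β-ol, via bisphenol ketal 33 (not isolated)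
Conditions: NaSEt (10 equiv), DMF, 120 °C; then 2 M HCl, THF, rt
Reagents that add atoms: water, O
Why: Thiolate SN2 attack on both aryl methyl ethers frees the two phenols without touching secondary C–O bonds or the alkyl boronate, and aqueous acid then hydrolyses the dioxolane to the side-chain ketone.

Step 24
Reactants: 34 the 6β-hydroxy bisphenol
Product: 35 3β-boronate of the target: the cis-fused dihydronaphthofuran with C6–O2' (α) and C7–C3' (α), 12-hydroxy, 3β-(4,4,5,5-tetramethyl-1,3,2-dioxaborolan-2-yl)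
Conditions: PPh3, DIAD, THF, 0 °C → 50 °C
Reagents that add atoms: none
Why: Intramolecular Mitsunobu etherification: the naphthol oxygen on the axial 7α-aryl group displaces the activated, antiperiplanar 6β-oxygen in a 5-exo-tet SN2 step, which inverts C6 to the 6α-ether and closes the cis-fused dihydrofuran; the C3 boronate is the only other sp3 oxygen-precursor site and is inert.

Step 25
Reactants: 35 the 3β-boronate
Product: 36 the target CNP0584944.1: 3β,12-dihydroxyabieta-8,11,13-triene bridged from C6 (α-O) and C7 (α-C) to O2' and C3' of 1'-isopropyl-6'-methyl-5'-(4-methyl-3-oxopentyl)naphthalene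
Conditions: NaBO3·4H2O, THF/H2O, rt
Reagents that add atoms: sodium perborate, [Na+].[O-]OB=O
Why: Perborate oxidation of the secondary alkyl boronate proceeds by 1,2-migration with retention, so the 3β-boronate becomes the 3β-hydroxyl while phenols and ketone are left alone.

**Compound list**

1 | 4-bromo-1-iodo-2-methoxybenzene | COc1cc(Br)ccc1I | starting material
2 | 4-bromo-2-methoxy-1-(propan-2-yl)benzene | COc1cc(Br)ccc1C(C)C | intermediate
3 | [3-methoxy-4-(propan-2-yl)phenyl]boronic acid | COc1cc(B(O)O)ccc1C(C)C | intermediate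
4 | 3-methylcyclopent-2-en-1-one | CC1=CC(=O)CC1 | starting material
5 | (S)-3-[3-methoxy-4-(propan-2-yl)phenyl]-3-methylcyclopentan-1-one | C[C@]1(c2ccc(C(C)C)c(OC)c2)CCC(=O)C1 | intermediate
6 | {[(S)-4-[3-methoxy-4-(propan-2-yl)phenyl]-4-methylcyclopent-1-en-1-yl]oxy}trimethylsilane | C[C@]1(c2ccc(C(C)C)c(OC)c2)CC=C(O[Si](C)(C)C)C1 | intermediate
7 | (S)-3-[3-methoxy-4-(propan-2-yl)phenyl]-3-methyl-5-oxopentanoic acid | C[C@](CC=O)(CC(=O)O)c1ccc(C(C)C)c(OC)c1 | intermediate
8 | (S)-5-hydroxy-3-[3-methoxy-4-(propan-2-yl)phenyl]-3-methylpentanoic acid | C[C@](CCO)(CC(=O)O)c1ccc(C(C)C)c(OC)c1 | intermediate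
9 | (S)-4-[3-methoxy-4-(propan-2-yl)phenyl]-4-methyloxan-2-one | C[C@]1(c2ccc(C(C)C)c(OC)c2)CCOC(=O)C1 | intermediate
10 | (S)-4-[2-bromo-5-methoxy-4-(propan-2-yl)phenyl]-4-methyloxan-2-one | C[C@]1(c2cc(OC)c(C(C)C)cc2Br)CCOC(=O)C1 | intermediate
11 | (4S)-4-[2-bromo-5-methoxy-4-(propan-2-yl)phenyl]-3-(2-hydroxypropan-2-yl)-4-methyloxan-2-one (either C3 epimer) | C[C@]1(c2cc(OC)c(C(C)C)cc2Br)CCOC(=O)C1C(C)(C)O | intermediate
12 | 2-{(4S)-4-[2-bromo-5-methoxy-4-(propan-2-yl)phenyl]-4-methyl-2-oxooxan-3-yl}propan-2-yl acetate | C[C@]1(c2cc(OC)c(C(C)C)cc2Br)CCOC(=O)C1C(C)(C)OC(C)=O | intermediate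
13 | (S)-4-[2-bromo-5-methoxy-4-(propan-2-yl)phenyl]-4-methyl-3-(propan-2-ylidene)oxan-2-one | C[C@]1(c2cc(OC)c(C(C)C)cc2Br)CCOC(=O)C1=C(C)C | intermediate
14 | (S)-4-[2-bromo-5-methoxy-4-(propan-2-yl)phenyl]-6-hydroxy-4-methyl-3-(propan-2-ylidene)hexan-2-one | CC(=O)C(=C(C)C)[C@](C)(CCO)c1cc(OC)c(C(C)C)cc1Br | intermediate
15 | (S)-3-[2-bromo-5-methoxy-4-(propan-2-yl)phenyl]-3-methyl-5-oxo-4-(propan-2-ylidene)hexanoic acid | CC(=O)C(=C(C)C)[C@](C)(CC(=O)O)c1cc(OC)c(C(C)C)cc1Br | intermediate
16 | 2-[(1R)-7-methoxy-1-methyl-3-oxo-6-(propan-2-yl)-2-(propan-2-ylidene)-1,2,3,4-tetrahydronaphthalen-1-yl]acetic acid | COc1cc2c(cc1C(C)C)CC(=O)C(=C(C)C)[C@]2(C)CC(=O)O | intermediate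
17 | 1,3-dioxoisoindolin-2-yl 2-[(1R)-7-methoxy-1-methyl-3-oxo-6-(propan-2-yl)-2-(propan-2-ylidene)-1,2,3,4-tetrahydronaphthalen-1-yl]acetate | COc1cc2c(cc1C(C)C)CC(=O)C(=C(C)C)[C@]2(C)CC(=O)ON1C(=O)c2ccccc2C1=O | intermediate
18 | 4,4,5,5-tetramethyl-2-vinyl-1,3,2-dioxaborolane | C=CB1OC(C)(C)C(C)(C)O1 | starting material
19 | 12-methoxy-3β-(4,4,5,5-tetramethyl-1,3,2-dioxaborolan-2-yl)abieta-8,11,13-trien-6-one (5α-H, 10β-CH3) | O=C1Cc2cc(C(C)C)c(OC)cc2[C@@]2(C)CC[C@H](B3OC(C)(C)C(C)(C)O3)C(C)(C)[C@@H]21 | intermediate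
20 | 6-methoxy-3,4-dihydronaphthalen-1(2H)-one | COc1ccc2c(c1)CCCC2=O | starting material
21 | 5-bromo-6-methoxy-3,4-dihydronaphthalen-1(2H)-one | COc1ccc2c(c1Br)CCCC2=O | intermediate
22 | 6-methoxy-5-(propan-2-yl)-3,4-dihydronaphthalen-1(2H)-one | COc1ccc2c(c1C(C)C)CCCC2=O | intermediate
23 | 6-methoxy-2-methyl-5-(propan-2-yl)-3,4-dihydronaphthalen-1(2H)-one (racemic) | COc1ccc2c(c1C(C)C)CCC(C)C2=O | intermediate
24 | 6-methoxy-2-methyl-5-(propan-2-yl)-3,4-dihydronaphthalen-1-yl trifluoromethanesulfonate | COc1ccc2c(c1C(C)C)CCC(C)=C2OS(=O)(=O)C(F)(F)F | intermediate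
25 | 6-methoxy-2-methyl-5-(propan-2-yl)naphthalen-1-yl trifluoromethanesulfonate | COc1ccc2c(OS(=O)(=O)C(F)(F)F)c(C)ccc2c1C(C)C | intermediate
26 | 4-methylpent-1-en-3-ol (racemic) | C=CC(O)C(C)C | starting material
27 | 1-[6-methoxy-2-methyl-5-(propan-2-yl)naphthalen-1-yl]-4-methylpentan-3-one | COc1ccc2c(CCC(=O)C(C)C)c(C)ccc2c1C(C)C | intermediate
28 | 2-{2-[6-methoxy-2-methyl-5-(propan-2-yl)naphthalen-1-yl]ethyl}-2-(propan-2-yl)-1,3-dioxolane | COc1ccc2c(CCC3(C(C)C)OCCO3)c(C)ccc2c1C(C)C | intermediate
29 | 7-lithio derivative of 28 (aryllithium ortho to the methoxy group) | COc1c([Li])cc2c(CCC3(C(C)C)OCCO3)c(C)ccc2c1C(C)C | intermediate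
30 | 2-{2-[7-iodo-6-methoxy-2-methyl-5-(propan-2-yl)naphthalen-1-yl]ethyl}-2-(propan-2-yl)-1,3-dioxolane | COc1c(I)cc2c(CCC3(C(C)C)OCCO3)c(C)ccc2c1C(C)C | intermediate
31 | 12-methoxy-7α-(1'-isopropyl-2'-methoxy-6'-methyl-5'-{2-[2-(propan-2-yl)-1,3-dioxolan-2-yl]ethyl}naphthalen-3'-yl)-3β-(4,4,5,5-tetramethyl-1,3,2-dioxaborolan-2-yl)abieta-8,11,13-trien-6-one | Cc1ccc2c(C(C)C)c(OC)c(cc2c1CCC1(C(C)C)OCCO1)[C@H]1c2cc(C(C)C)c(OC)cc2[C@@]2(C)CC[C@H](B3OC(C)(C)C(C)(C)O3)C(C)(C)[C@@H]2C1=O | intermediate
32 | 6β-alcohol of 31 (7α-aryl, 6β-OH) | Cc1ccc2c(C(C)C)c(OC)c(cc2c1CCC1(C(C)C)OCCO1)[C@H]1c2cc(C(C)C)c(OC)cc2[C@@]2(C)CC[C@H](B3OC(C)(C)C(C)(C)O3)C(C)(C)[C@@H]2[C@@H]1O | intermediate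
33 | bisphenol ketal: 32 with both aryl methyl ethers cleaved (12-OH, 2'-OH), dioxolane intact | Cc1ccc2c(C(C)C)c(O)c(cc2c1CCC1(C(C)C)OCCO1)[C@H]1c2cc(C(C)C)c(O)cc2[C@@]2(C)CC[C@H](B3OC(C)(C)C(C)(C)O3)C(C)(C)[C@@H]2[C@@H]1O | intermediate
34 | 12-hydroxy-7α-[2'-hydroxy-1'-isopropyl-6'-methyl-5'-(4-methyl-3-oxopentyl)naphthalen-3'-yl]-3β-(4,4,5,5-tetramethyl-1,3,2-dioxaborolan-2-yl)abieta-8,11,13-trien-6β-ol | Cc1ccc2c(C(C)C)c(O)c(cc2c1CCC(=O)C(C)C)[C@H]1c2cc(C(C)C)c(O)cc2[C@@]2(C)CC[C@H](B3OC(C)(C)C(C)(C)O3)C(C)(C)[C@@H]2[C@@H]1O | intermediate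
35 | 3β-(4,4,5,5-tetramethyl-1,3,2-dioxaborolan-2-yl) analogue of the target (cis-fused dihydronaphthofuran, 6α-O, 7α-C, 12-OH) | Cc1ccc2c(C(C)C)c3c(cc2c1CCC(=O)C(C)C)[C@H]1c2cc(C(C)C)c(O)cc2[C@@]2(C)CC[C@H](B4OC(C)(C)C(C)(C)O4)C(C)(C)[C@@H]2[C@H]1O3 | intermediate
36 | CNP0584944.1 (3β,12-dihydroxy; 5α-H, 10β-CH3; 6α-O and 7α-C bridged to O2' and C3' of the naphthalene) | Cc1ccc2c(C(C)C)c3c(cc2c1CCC(=O)C(C)C)[C@H]1c2cc(C(C)C)c(O)cc2[C@@]2(C)CC[C@H](O)C(C)(C)[C@@H]2[C@H]1O3 | target

**Step count.** Total: 25 steps. Longest linear sequence: 17 steps (steps 1–12, then 21–25); the naphthalene fragment takes 8 steps (13–20).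

**Steps most likely to fail, with fallbacks**

First, step 12 (proposed new method). The process at risk is premature hydrogen transfer to the C1 radical or to the α-boryl radical before the second C–C bond forms, or intramolecular hydrogen abstraction from the doubly activated C7 methylene, giving open-chain or simply reduced material. The fallback uses known radical chain chemistry and makes the two bonds in separate operations; it sets out from 16 and returns at 19. Acid 16 is condensed with 1-hydroxypyridine-2(1H)-thione and N,N'-dicyclohexylcarbodiimide to the O-acyl thiohydroxamate (Barton ester) F1. Visible-light irradiation of F1 in neat 18 should give, by decarboxylation, addition of the C1 radical to the vinyl boronate and pyridylthio group transfer, the α-(pyridin-2-ylsulfanyl) boronate F2, in which C1–C2 is in place. Slow addition of Bu3SnH and AIBN to F2 in refluxing benzene at high dilution then regenerates the α-boryl radical with almost no hydrogen donor present, so the 6-endo closure onto C4 has time to occur and 19 is reached.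

Second, step 24. The process at risk is failure to activate the hindered axial 6β-hydroxyl (flanked by the axial methyls on C10 and C4), with elimination toward C5 or C7 taking over. The fallback avoids the free naphthol and the phosphonium intermediate; it sets out from 32 and returns at 35. The 6β-alcohol 32 is converted with trifluoromethanesulfonic anhydride and 2,6-di-tert-butyl-4-methylpyridine at −78 °C into the 6β-triflate F3. The neighbouring 2'-methoxy oxygen should displace the triflate from the α face, and the oxonium ion loses methyl triflate to give the cyclised 12-methyl ether ketal F4. NaSEt in DMF then cleaves the remaining aryl methyl ether to the phenol ketal F5, and aqueous HCl releases the ketone to give 35.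

Third, step 18. The process at risk is sluggish oxidative addition at the di-ortho-substituted naphthyl triflate and loss of regiocontrol in the β-hydride elimination, giving allylic alcohol or enone by-products. The fallback replaces the Heck reaction by a homoenolate cross-coupling; it sets out from 25 and returns at 27. 1-(Propan-2-yl)cyclopropan-1-ol F6 is prepared from methyl 2-methylpropanoate with EtMgBr and Ti(Oi-Pr)4 (Kulinkovich reaction). Coupling of F6 with triflate 25 under Pd(OAc)2, XPhos and Cs2CO3 in toluene at 80 °C should open the cyclopropanol to the palladium homoenolate and give ketone 27 directly.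

Further compounds
F1 | step 12 | 2-thioxopyridin-1(2H)-yl 2-[(1R)-7-methoxy-1-methyl-3-oxo-6-(propan-2-yl)-2-(propan-2-ylidene)-1,2,3,4-tetrahydronaphthalen-1-yl]acetate | COc1cc2c(cc1C(C)C)CC(=O)C(=C(C)C)[C@]2(C)CC(=O)ON1C=CC=CC1=S
F2 | step 12 | (4R)-7-methoxy-4-methyl-6-(propan-2-yl)-3-(propan-2-ylidene)-4-[3-(pyridin-2-ylsulfanyl)-3-(4,4,5,5-tetramethyl-1,3,2-dioxaborolan-2-yl)propyl]-3,4-dihydronaphthalen-2(1H)-one (either epimer at the sulfur-bearing carbon) | COc1cc2c(cc1C(C)C)CC(=O)C(=C(C)C)[C@]2(C)CCC(Sc1ccccn1)B1OC(C)(C)C(C)(C)O1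
F3 | step 24 | 6β-trifluoromethanesulfonate of 32 | Cc1ccc2c(C(C)C)c(OC)c(cc2c1CCC1(C(C)C)OCCO1)[C@H]1c2cc(C(C)C)c(OC)cc2[C@@]2(C)CC[C@H](B3OC(C)(C)C(C)(C)O3)C(C)(C)[C@@H]2[C@@H]1OS(=O)(=O)C(F)(F)F
F4 | step 24 | cyclised dihydronaphthofuran with 12-methoxy group, side-chain dioxolane and 3β-boronate | Cc1ccc2c(C(C)C)c3c(cc2c1CCC1(C(C)C)OCCO1)[C@H]1c2cc(C(C)C)c(OC)cc2[C@@]2(C)CC[C@H](B4OC(C)(C)C(C)(C)O4)C(C)(C)[C@@H]2[C@H]1O3
F5 | step 24 | cyclised dihydronaphthofuran with 12-hydroxyl, side-chain dioxolane and 3β-boronate | Cc1ccc2c(C(C)C)c3c(cc2c1CCC1(C(C)C)OCCO1)[C@H]1c2cc(C(C)C)c(O)cc2[C@@]2(C)CC[C@H](B4OC(C)(C)C(C)(C)O4)C(C)(C)[C@@H]2[C@H]1O3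
F6 | step 18 | 1-(propan-2-yl)cyclopropan-1-ol | CC(C)C1(O)CC1
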